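## Retrosynthetic overview

1. The TBS ether is removed last. Before that, ring-closing metathesis closes the only ring, the six-membered lactone O1–C2(=O)–C3=C4–C5–C6, from the 2-substituted acrylate of an (R)-homoallylic alcohol. That alcohol comes from Brown allylation of an (E)-2-(acetoxymethyl)enal.
2. The enal comes from a one-flask, three-component union of a homoallylic C6 cuprate, propiolaldehyde diethyl acetal and bromomethyl acetate (syn-carbocupration, then alkylation of the alkenylcuprate). This forms the bond between the =CH of the central alkene and the CH2CH2 tether, and also the C–CH2OAc bond.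
3. The enabling feature is the central trisubstituted alkene. Its fully substituted carbon carries two oxygenated carbons (CH2OAc and lactone C6–O), and its =CH carbon carries the tether cis to CH2OAc. This 2-alkylidene-1,3-dioxygenated C3 unit is propiolaldehyde at the alkyne level. The cis pair corresponds to a syn addition across C≡C, and C6 held at the aldehyde level as an acetal steers copper to the inner alkyne carbon.
4. The C6 nucleophile comes from (Z)-3-methylpent-2-en-4-yn-1-ol, which already holds the Z-trisubstituted allylic alcohol and all six carbons.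
5. The acrylic acid comes from triethyl phosphonoacetate, homoprenyl bromide and formaldehyde.

Key step: step 5

Assumption: (Z)-3-methylpent-2-en-4-yn-1-ol is used as the geometrically pure Z isomer, and this geometry is carried unchanged into the target.

## Route

Step 1
Reactants: 1 (Z)-3-methylpent-2-en-4-yn-1-ol
Product: 2 tert-butyl(dimethyl){[(2Z)-3-methylpent-2-en-4-yn-1-yl]oxy}silane
Conditions: TBSCl, imidazole, CH2Cl2, 0 °C → rt
Reagents that add atoms: tert-butyldimethylsilyl chloride, CC(C)(C)[Si](C)(C)Cl
Why: Imidazole-promoted silylation of a primary alcohol (standard silyl ether protection) should hide the acidic OH from the organolithium and cuprate chemistry of step 5 without touching the Z-enyne.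

Step 2
Reactants: 2 TBS-protected enyne
Product: 3 tert-butyl(dimethyl){[(2Z)-3-methylpenta-2,4-dien-1-yl]oxy}silane
Conditions: H2 (1 atm), Lindlar catalyst, quinoline, hexane, rt, stopped after one equivalent of H2
Reagents that add atoms: none
Why: In the Lindlar semihydrogenation the poisoned palladium surface reduces the terminal alkyne much faster than the resulting diene, so the vinyl group should form while the trisubstituted Z alkene keeps its geometry.

Step 3
Reactants: 3 TBS-protected (Z)-dienol
Product: 5 (3Z)-5-{[tert-butyl(dimethyl)silyl]oxy}-3-methylpent-3-en-1-ol, via B-alkyl-9-BBN 4 (not isolated)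
Conditions: 9-BBN, THF, 0 °C → rt; then NaOH, H2O2, 0 °C
Reagents that add atoms: 9-BBN, [H]B1C2CCCC1CCC2 (boron and bicycle stay in 4 only); hydrogen peroxide, OO
Why: In this hydroboration–oxidation the bulky 9-BBN places boron on the terminal CH2 of the monosubstituted vinyl group (anti-Markovnikov), leaves the hindered trisubstituted alkene alone, and alkaline peroxide then replaces boron by OH.

Step 4
Reactants: 5 homoallylic alcohol
Product: 6 tert-butyl{[(2Z)-5-iodo-3-methylpent-2-en-1-yl]oxy}dimethylsilane
Conditions: I2, PPh3, imidazole, CH2Cl2, 0 °C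
Reagents that add atoms: iodine, II
Why: In this Appel-type iodination the alkoxyphosphonium ion is displaced by iodide in an SN2 step at the unhindered primary carbon, under conditions that spare the silyl ether and the alkene.

Step 5
Reactants: 6 homoallylic iodide; 7 3,3-diethoxyprop-1-yne (propiolaldehyde diethyl acetal); 8 bromomethyl acetate
Product: 12 (2E,6Z)-8-{[tert-butyl(dimethyl)silyl]oxy}-2-(diethoxymethyl)-6-methylocta-2,6-dien-1-yl acetate, via alkyllithium 9 (not isolated), via lithium dialkylcuprate 10 (not isolated), via lithium dialkenylcuprate 11 (not isolated)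
Conditions: t-BuLi (2 equiv), Et2O–pentane, −78 °C; CuBr·SMe2 (0.5 equiv), Et2O, −40 °C; 7 (1 equiv), −40 → −30 °C; 8 (1.3 equiv), −45 → −25 °C; NH4Cl/NH3 (aq)
Reagents that add atoms: tert-butyllithium, [Li]C(C)(C)C (lithium of 9–11 only); copper(I) bromide–dimethyl sulfide, [Cu]Br.CSC (copper of 10 and 11 only)
Why: In a syn-carbocupration the Gilman reagent 10 delivers its homoallylic CH2 to the terminal alkyne carbon of 7 and copper to the inner carbon, because the two acetal oxygens polarise the triple bond and hold lithium (the reversed, linear regiochemistry known for lithium dialkylcuprates and propiolaldehyde acetals in Et2O), giving alkenylcuprate 11 with the new chain and copper cis. The C(sp2)–Cu bond is then alkylated with retention by the α-acyloxy halide 8 (oxidative addition and reductive elimination at copper), so the chain ends cis to CH2OAc and trans to the acetal carbon, which is the geometry of the target. The closest known reaction type is the Normant-type three-component alkene synthesis, that is, carbocupration of an acetylenic acetal followed by trapping of the alkenylcuprate with a reactive alkyl halide. No ring is closed and no stereocentre is formed; the only stereochemical element, the trisubstituted C=C, is fixed by the syn addition and by retention in the trapping. The step needs regioselectivity (secured by the acetal), survival of 11 against β-elimination of ethoxide to an ethoxyallene (secured by staying below −25 °C and by the high SN2 reactivity of 8), and chemoselectivity for C–Br over the acetate carbonyl, the allylic silyl ether and the allylic acetate of the product (soft alkenylcuprate, low temperature, slight excess of 8). One flask should thus create two C–C bonds, the alkene geometry, the acetate and the aldehyde oxidation level from which the lactone carbinol is made.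

Step 6
Reactants: 12 acetal
Product: 13 (2E,6Z)-8-{[tert-butyl(dimethyl)silyl]oxy}-2-formyl-6-methylocta-2,6-dien-1-yl acetate
Conditions: 10% aq oxalic acid on SiO2, CH2Cl2, rt
Reagents that add atoms: water, O
Why: Acid-catalysed acetal hydrolysis runs through an allyl-stabilised oxocarbenium ion and is therefore fast enough to spare the TBS ether and the acetate, and the enal formed already has the thermodynamically preferred geometry (CHO trans to the chain).

Step 7
Reactants: 13 enal
Product: 15 (2E,6Z)-8-{[tert-butyl(dimethyl)silyl]oxy}-2-[(1R)-1-hydroxybut-3-en-1-yl]-6-methylocta-2,6-dien-1-yl acetate, via diisopinocampheylborinate 14 (not isolated)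
Conditions: (+)-Ipc2BOMe, allylMgBr, Et2O, 0 °C → rt; 13, −78 °C; then MeOH, pH 7 buffer, H2O2, 0 °C
Reagents that add atoms: allylmagnesium bromide, C=CC[Mg]Br; (+)-B-methoxydiisopinocampheylborane, COB([C@H]1C[C@H]2C[C@@H]([C@@H]1C)C2(C)C)[C@H]1C[C@H]2C[C@@H]([C@@H]1C)C2(C)C (boron and Ipc groups stay in 14 only)
Why: In the Brown asymmetric allylboration the allyl group is transferred through a closed chair transition state in which the isopinocampheyl groups derived from (−)-α-pinene expose the Re face of the aldehyde, which should set the single stereocentre as R, while the esters are inert to the allylborane at −78 °C and the buffered work-up keeps the acetate.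

Step 8
Reactants: 16 triethyl phosphonoacetate; 17 5-bromo-2-methylpent-2-ene
Product: 19 ethyl 2-(diethoxyphosphoryl)-6-methylhept-5-enoate (racemic), via sodium phosphonate carbanion 18 (not isolated)
Conditions: NaH, THF, 0 °C; then 17, NaI (cat.), DMF, 60 °C
Reagents that add atoms: none
Why: This is an SN2 alkylation of the stabilised phosphonoacetate carbanion with a primary homoallylic bromide, the standard entry to α-substituted Horner–Wadsworth–Emmons reagents.

Step 9
Reactants: 19 α-alkylated phosphonate
Product: 20 ethyl 6-methyl-2-methylidenehept-5-enoate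
Conditions: 37% aq HCHO, K2CO3, H2O, 80 °C
Reagents that add atoms: formaldehyde, C=O
Why: Horner–Wadsworth–Emmons olefination with aqueous formaldehyde under carbonate conditions gives the 1,1-disubstituted acrylate directly, with loss of water-soluble diethyl phosphate.

Step 10
Reactants: 20 ethyl ester
Product: 22 6-methyl-2-methylidenehept-5-enoic acid, via lithium carboxylate 21 (not isolated)
Conditions: LiOH, THF–MeOH–H2O, rt; then 1 M HCl
Reagents that add atoms: lithium hydroxide, [Li+].[OH-]
Why: This is saponification of an unhindered ethyl ester, and the α-substituted acrylate is a poor Michael acceptor for hydroxide at room temperature.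

Step 11
Reactants: 15 (R)-homoallylic alcohol; 22 acrylic acid
Product: 23 (4R,5E,9Z)-5-(acetoxymethyl)-11-{[tert-butyl(dimethyl)silyl]oxy}-9-methylundeca-1,5,9-trien-4-yl 6-methyl-2-methylidenehept-5-enoate
Conditions: DCC, DMAP (cat.), CH2Cl2, 0 °C → rt
Reagents that add atoms: none
Why: Steglich esterification acylates the secondary allylic alcohol under neutral conditions without breaking its C–O bond, so the configuration is kept, and it should be fast enough to outrun 1,3-acetyl migration.

Step 12
Reactants: 23 diene ester
Product: 24 (2E,6Z)-8-{[tert-butyl(dimethyl)silyl]oxy}-6-methyl-2-[(2R)-5-(4-methylpent-3-en-1-yl)-6-oxo-3,6-dihydro-2H-pyran-2-yl]octa-2,6-dien-1-yl acetate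
Conditions: Grubbs II (cat.), 1,4-benzoquinone (cat.), CH2Cl2 (2 mM), 40 °C
Reagents that add atoms: none
Why: In this ring-closing metathesis the ruthenium carbene loads on the monosubstituted terminal alkene and closes the six-membered ring onto the 1,1-disubstituted acrylate alkene (a known route to 3-alkyl-5,6-dihydropyran-2-ones), loss of ethene drives it, and the three trisubstituted alkenes are hindered and could only give strained or medium rings.

Step 13
Reactants: 24 TBS-protected lactone
Product: 25 (2E,6Z)-8-hydroxy-6-methyl-2-[(2R)-5-(4-methylpent-3-en-1-yl)-6-oxo-3,6-dihydro-2H-pyran-2-yl]octa-2,6-dien-1-yl acetate (target)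
Conditions: HF·pyridine, pyridine, THF, 0 °C → rt
Reagents that add atoms: none
Why: Fluoride-induced desilylation of the primary allylic TBS ether with pyridine-buffered HF·pyridine should leave the acetate, the lactone, the alkenes and the stereocentre untouched.

## Compound list

1 | (Z)-3-methylpent-2-en-4-yn-1-ol | C#C/C(C)=C\CO | starting material
2 | tert-butyl(dimethyl){[(2Z)-3-methylpent-2-en-4-yn-1-yl]oxy}silane | C#C/C(C)=C\CO[Si](C)(C)C(C)(C)C | intermediate
3 | tert-butyl(dimethyl){[(2Z)-3-methylpenta-2,4-dien-1-yl]oxy}silane | C=C/C(C)=C\CO[Si](C)(C)C(C)(C)C | intermediate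
4 | 9-[(3Z)-5-{[tert-butyl(dimethyl)silyl]oxy}-3-methylpent-3-en-1-yl]-9-borabicyclo[3.3.1]nonane | C1CCC2CCCC1B2CC/C(C)=C\CO[Si](C)(C)C(C)(C)C | intermediate
5 | (3Z)-5-{[tert-butyl(dimethyl)silyl]oxy}-3-methylpent-3-en-1-ol | OCC/C(C)=C\CO[Si](C)(C)C(C)(C)C | intermediate
6 | tert-butyl{[(2Z)-5-iodo-3-methylpent-2-en-1-yl]oxy}dimethylsilane | ICC/C(C)=C\CO[Si](C)(C)C(C)(C)C | intermediate
7 | 3,3-diethoxyprop-1-yne | C#CC(OCC)OCC | starting material
8 | bromomethyl acetate | CC(=O)OCBr | starting material
9 | [(3Z)-5-{[tert-butyl(dimethyl)silyl]oxy}-3-methylpent-3-en-1-yl]lithium | [Li]CC/C(C)=C\CO[Si](C)(C)C(C)(C)C | intermediate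
10 | lithium bis[(3Z)-5-{[tert-butyl(dimethyl)silyl]oxy}-3-methylpent-3-en-1-yl]cuprate | [Li+].[Cu-](CC/C(C)=C\CO[Si](C)(C)C(C)(C)C)CC/C(C)=C\CO[Si](C)(C)C(C)(C)C | intermediate
11 | lithium bis[1,1-diethoxy-8-silyloxy-6-methylocta-2,6-dien-2-yl]cuprate (chain cis to Cu, 6Z) | [Li+].[Cu-](/C(=C\CC/C(C)=C\CO[Si](C)(C)C(C)(C)C)C(OCC)OCC)/C(=C\CC/C(C)=C\CO[Si](C)(C)C(C)(C)C)C(OCC)OCC | intermediate
12 | (2E,6Z)-8-{[tert-butyl(dimethyl)silyl]oxy}-2-(diethoxymethyl)-6-methylocta-2,6-dien-1-yl acetate | CC(=O)OC/C(=C\CC/C(C)=C\CO[Si](C)(C)C(C)(C)C)C(OCC)OCC | intermediate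
13 | (2E,6Z)-8-{[tert-butyl(dimethyl)silyl]oxy}-2-formyl-6-methylocta-2,6-dien-1-yl acetate | CC(=O)OC/C(=C\CC/C(C)=C\CO[Si](C)(C)C(C)(C)C)C=O | intermediate
14 | diisopinocampheylborinate of 15 | CC(=O)OC/C(=C\CC/C(C)=C\CO[Si](C)(C)C(C)(C)C)[C@H](OB([C@H]1C[C@H]2C[C@@H]([C@@H]1C)C2(C)C)[C@H]1C[C@H]2C[C@@H]([C@@H]1C)C2(C)C)CC=C | intermediate
15 | (2E,6Z)-8-{[tert-butyl(dimethyl)silyl]oxy}-2-[(1R)-1-hydroxybut-3-en-1-yl]-6-methylocta-2,6-dien-1-yl acetate | CC(=O)OC/C(=C\CC/C(C)=C\CO[Si](C)(C)C(C)(C)C)[C@H](O)CC=C | intermediate
16 | triethyl phosphonoacetate | CCOC(=O)CP(=O)(OCC)OCC | starting material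
17 | 5-bromo-2-methylpent-2-ene | CC(C)=CCCBr | starting material
18 | sodium salt of triethyl phosphonoacetate | CCOC(=O)[CH-]P(=O)(OCC)OCC.[Na+] | intermediate
19 | ethyl 2-(diethoxyphosphoryl)-6-methylhept-5-enoate (racemic) | CCOC(=O)C(CCC=C(C)C)P(=O)(OCC)OCC | intermediate
20 | ethyl 6-methyl-2-methylidenehept-5-enoate | CCOC(=O)C(=C)CCC=C(C)C | intermediate
21 | lithium 6-methyl-2-methylidenehept-5-enoate | [Li+].[O-]C(=O)C(=C)CCC=C(C)C | intermediate
22 | 6-methyl-2-methylidenehept-5-enoic acid | OC(=O)C(=C)CCC=C(C)C | intermediate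
23 | (4R,5E,9Z)-5-(acetoxymethyl)-11-{[tert-butyl(dimethyl)silyl]oxy}-9-methylundeca-1,5,9-trien-4-yl 6-methyl-2-methylidenehept-5-enoate | CC(=O)OC/C(=C\CC/C(C)=C\CO[Si](C)(C)C(C)(C)C)[C@H](OC(=O)C(=C)CCC=C(C)C)CC=C | intermediate
24 | TBS ether of the target | CC(=O)OC/C(=C\CC/C(C)=C\CO[Si](C)(C)C(C)(C)C)[C@H]1CC=C(CCC=C(C)C)C(=O)O1 | intermediate
25 | (2E,6Z)-8-hydroxy-6-methyl-2-[(2R)-5-(4-methylpent-3-en-1-yl)-6-oxo-3,6-dihydro-2H-pyran-2-yl]octa-2,6-dien-1-yl acetate | CC(=O)OC/C(=C\CC/C(C)=C\CO)[C@H]1CC=C(CCC=C(C)C)C(=O)O1 | target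

## Step count and risks

Total step count: 13. Longest linear sequence: 10 (steps 1–7 and 11–13).

**Step 5.** Several processes could compete with the intended coupling:
- The cuprate may deprotonate the terminal alkyne instead of adding to it.
- Regiocontrol in the carbocupration may erode.
- The alkenylcuprate may lose ethoxide by β-elimination before it is trapped.
- Remaining cuprate may attack the freshly formed allylic acetate.

The fallback sets out from 6 and comes back at 13. Cuprate 10, made from 6 as in step 5, is added to diethyl ethoxymethylenemalonate (addition–elimination, Et2O–THF, −78 → 0 °C). This forms the same C–C bond on a symmetric acceptor and should give the diethyl alkylidenemalonate F1. DIBAL-H (CH2Cl2, −78 °C) reduces both esters to the 2-alkylidenepropane-1,3-diol F2. MnO2 (CH2Cl2, rt) oxidises one allylic CH2OH, and through the easy E/Z equilibration of 2-substituted enals the product is expected to settle with CHO trans to the chain as the hydroxy enal F3. Ac2O and pyridine then give 13. Here thermodynamic control of the geometry replaces kinetic syn addition.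

**Step 12.** The hindered, electron-poor 1,1-disubstituted acrylate alkene may engage too slowly. Dimerisation through the terminal alkene or metathesis at the prenyl-type alkenes could then take over. The fallback sets out from 15 and comes back at 24. Compound 15 is esterified with acryloyl chloride (Et3N, CH2Cl2, 0 °C) to the acrylate F4. Its ring-closing metathesis joins two monosubstituted alkenes and should give the 3-unsubstituted dihydropyranone F5. I2/pyridine (α-iodination of the unsaturated lactone by the addition–elimination mode) gives the 3-iodo lactone F6. Negishi coupling with (4-methylpent-3-en-1-yl)zinc bromide F7, made from 17 and zinc dust, installs the side chain and gives 24.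

**Step 2.** Over-reduction of the conjugated diene and Z-to-E isomerisation on palladium may accompany the semihydrogenation. The fallback sets out from 2 and comes back at 5. The terminal alkyne of 2 is hydroborated directly with dicyclohexylborane (THF, 0 °C) to the dienylborane F8. Mild oxidation (NaBO3·4H2O, THF–H2O) gives the β,γ-unsaturated aldehyde F9, which is reduced at once with NaBH4 (MeOH, 0 °C) to 5. Compounds 3 and 4 are bypassed.

Further compounds
F1 | step 5 | diethyl 2-[(3Z)-5-{[tert-butyl(dimethyl)silyl]oxy}-3-methylpent-3-en-1-ylidene]propanedioate | CCOC(=O)C(=CCC/C(C)=C\CO[Si](C)(C)C(C)(C)C)C(=O)OCC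
F2 | step 5 | 2-[(3Z)-5-{[tert-butyl(dimethyl)silyl]oxy}-3-methylpent-3-en-1-ylidene]propane-1,3-diol | OCC(CO)=CCC/C(C)=C\CO[Si](C)(C)C(C)(C)C
F3 | step 5 | (2E,6Z)-8-{[tert-butyl(dimethyl)silyl]oxy}-2-(hydroxymethyl)-6-methylocta-2,6-dienal | OC/C(=C\CC/C(C)=C\CO[Si](C)(C)C(C)(C)C)C=O
F4 | step 12 | (4R,5E,9Z)-5-(acetoxymethyl)-11-{[tert-butyl(dimethyl)silyl]oxy}-9-methylundeca-1,5,9-trien-4-yl prop-2-enoate | CC(=O)OC/C(=C\CC/C(C)=C\CO[Si](C)(C)C(C)(C)C)[C@H](OC(=O)C=C)CC=C
F5 | step 12 | (2E,6Z)-8-{[tert-butyl(dimethyl)silyl]oxy}-6-methyl-2-[(2R)-6-oxo-3,6-dihydro-2H-pyran-2-yl]octa-2,6-dien-1-yl acetate | CC(=O)OC/C(=C\CC/C(C)=C\CO[Si](C)(C)C(C)(C)C)[C@H]1CC=CC(=O)O1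
F6 | step 12 | (2E,6Z)-8-{[tert-butyl(dimethyl)silyl]oxy}-2-[(2R)-5-iodo-6-oxo-3,6-dihydro-2H-pyran-2-yl]-6-methylocta-2,6-dien-1-yl acetate | CC(=O)OC/C(=C\CC/C(C)=C\CO[Si](C)(C)C(C)(C)C)[C@H]1CC=C(I)C(=O)O1
F7 | step 12 | (4-methylpent-3-en-1-yl)zinc bromide | CC(C)=CCC[Zn]Br
F8 | step 2 | dicyclohexyl[(1E,3Z)-5-{[tert-butyl(dimethyl)silyl]oxy}-3-methylpenta-1,3-dien-1-yl]borane | C1CCCCC1B(C1CCCCC1)/C=C/C(C)=C\CO[Si](C)(C)C(C)(C)C
F9 | step 2 | (3Z)-5-{[tert-butyl(dimethyl)silyl]oxy}-3-methylpent-3-enal | O=CC/C(C)=C\CO[Si](C)(C)C(C)(C)C
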